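Drimane-type locants are used (ring A: C1–C5, C10; ring B: C5–C10; C11 = OCH2 on C9; C12 = methyl on C8). Ring B is dissected at C6–C7 and C8–C9: the C7=C8 olefin is an alkyne inserted into the acyl–alkyl bond of a cyclobutanone (C5, C6, C9, C10) fused to ring A. The plan exploits that C12 and C11 sit on the adjacent carbons C8 and C9: tied through the C11 oxygen they are a propargyl ether tether, later a temporary oxolane. A rhodium-catalysed cut-and-sew of this alkyne-tethered cyclobutanone closes ring B as the C6 enone with C9 and C10 in place; reductive opening of the oxolane then releases the C8 methyl and the C11 hydroxyl for umbelliferone.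

Key step: step 7

Convention: β is the face of the C10 methyl, α the opposite face; the absolute configuration is that of the SMILES.
Assumption: dichloroketene adds to 4 anti to the pseudoaxial C4 methyl of the half-chair with equatorial OTBS, i.e. trans to the silyloxy group; were the facial preference the opposite, (R)-Me-CBS would be used in step 2 and nothing else changes.
Assumption: the trans-fused 7-en-6-one (C5–H anti to the C10 methyl) is the thermodynamic ring-fusion isomer of the 4,4,10-trimethyl decalin.

Step 1
Reactants: 1 4-methylcyclohex-2-en-1-one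
Product: 2 2,2,4-trimethylcyclohex-3-en-1-one
Conditions: KOtBu (2.2 equiv), MeI (2.5 equiv), tBuOH, 0 °C → rt
Reagents that add atoms: iodomethane, CI
Why: Deconjugative α,α-dialkylation: the extended dienolate is methylated twice at the α-carbon, which builds the C4 gem-dimethyl group and moves the olefin to the β,γ-position (future C5=C10); no stereocentre is formed.

Step 2
Reactants: 2 2,2,4-trimethylcyclohex-3-en-1-one
Product: 3 (1R)-2,2,4-trimethylcyclohex-3-en-1-ol
Conditions: (S)-2-methyl-CBS-oxazaborolidine [(S)-1-methyl-3,3-diphenyltetrahydro-1H,3H-pyrrolo[1,2-c][1,3,2]oxazaborole] (0.15 equiv), catecholborane (1.5 equiv), toluene, −78 → −20 °C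
Reagents that add atoms: none
Why: Corey–Bakshi–Shibata reduction: the catalyst differentiates the quaternary α-carbon from the α-methylene and should give the (R)-carbinol (future C3), while catecholborane leaves the trisubstituted olefin untouched.

Step 3
Reactants: 3 (1R)-2,2,4-trimethylcyclohex-3-en-1-ol
Product: 4 (R)-TBS ether of 3
Conditions: TBSOTf, 2,6-lutidine, CH2Cl2, 0 °C
Reagents that add atoms: tert-butyldimethylsilyl trifluoromethanesulfonate, CC(C)(C)[Si](C)(C)OS(=O)(=O)C(F)(F)F
Why: Silylation of the hindered neopentyl-type alcohol with the silyl triflate gives a robust bulky ether that also biases the ring conformation for step 4.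

Step 4
Reactants: 4 (R)-TBS ether of 3
Product: 6 cis-fused cyclobutanone, via dichlorocyclobutanone 5 (not isolated)
Conditions: Cl3CCOCl, Zn(Cu), POCl3, Et2O, 0 °C → rt; then Zn, AcOH, rt
Reagents that add atoms: trichloroacetyl chloride, ClC(=O)C(Cl)(Cl)Cl
Why: Dichloroketene [2+2] cycloaddition followed by zinc dechlorination: the ketene carbonyl carbon bonds to the less substituted olefin carbon (C5) and the CCl2 carbon to C10, so the quaternary C10 is set on the face anti to the pseudoaxial C4 methyl (trans to OTBS), the ring fusion is necessarily cis, and the minor C3 diastereomer is removed by chromatography.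

Step 5
Reactants: 7 3-(trimethylsilyl)prop-2-yn-1-ol
Product: 8 [3-(chloromethoxy)prop-1-yn-1-yl]trimethylsilane
Conditions: (CH2O)n, HCl (g), CH2Cl2, 0 °C
Reagents that add atoms: formaldehyde (as paraformaldehyde), C=O; hydrogen chloride, Cl
Why: Standard chloromethyl ether synthesis through the hemiformal; the crude reagent is used at once.

Step 6
Reactants: 6 cis-fused cyclobutanone; 8 [3-(chloromethoxy)prop-1-yn-1-yl]trimethylsilane
Product: 9 C9-alkylated cyclobutanone
Conditions: LiN(iPr)2, THF, −78 °C; then 8, −78 → −40 °C
Reagents that add atoms: none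
Why: Kinetic enolate alkylation: only the C9 methylene is deprotonated (C5–H is a hindered ring-fusion methine), O-alkylation is disfavoured because it would give a strained cyclobutene enol ether, and the electrophile enters on the convex face syn to the C10 methyl, which sets C9 with C11 cis to that methyl.

Step 7
Reactants: 9 C9-alkylated cyclobutanone
Product: 10 tricyclic 7-silyl enone
Conditions: [RhCl(C2H4)2]2 (5 mol %), P[3,5-(CF3)2C6H3]3 (20 mol %), 1,4-dioxane, 130 °C
Reagents that add atoms: none
Why: Monovalent rhodium, guided by π-coordination of the tethered alkyne, adds oxidatively to the strained C6–C9 acyl–alkyl bond; migratory insertion of the alkyne into the Rh–C9 bond forms C8–C9 and C(acyl)–C(vinyl) reductive elimination forms C6–C7. The closest known reaction type is the intramolecular rhodium-catalysed cut-and-sew (carboacylation) of cyclobutanones that carry an alkyne tether on the α-carbon, which gives fused cyclohexenones. The oxolane closes by 5-exo-dig carbometalation, and ring B closes as a six-membered enone by reductive elimination from the seven-membered acyl vinyl rhodacycle, a formal [4+2]. No new stereocentre arises: C9 passes to and from rhodium with retention and C10 and C5 are untouched, so C11 stays cis to the C10 methyl and the ring fusion is still cis. The step needs cleavage of C6–C9 and not C6–C5, and insertion ahead of decarbonylation; the tether on C9 makes only the proximal insertion productive, C5 is shielded by two quaternary neighbours, and the electron-poor phosphine together with the fast intramolecular insertion should suppress CO loss. The silyl cap protects the alkyne from terminal C–H side reactions and ends up on C7.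

Step 8
Reactants: 10 tricyclic 7-silyl enone
Product: 13 trans-fused 11-hydroxy enone, via ring-opened silyl ketone 11 (not isolated), via cis-fused hydroxy enone 12 (not isolated)
Conditions: SmI2 (2.5 equiv), THF–HMPA, −78 → 0 °C; then NaOMe, MeOH, 0 → 40 °C
Reagents that add atoms: none
Why: Reductive cleavage of a γ-alkoxy enone: two-electron reduction by SmI2 gives the C8 carbanion, which expels the C12–O bond by β-elimination; methoxide then removes the α-silyl group, conjugates the exocyclic olefin into ring B as the C8-methyl enone, and epimerises C5 through the enolate to the more stable trans-decalin (C5–H anti to the C10 methyl).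

Step 9
Reactants: 13 trans-fused 11-hydroxy enone
Product: 14 6β,11-diol
Conditions: NaBH4, CeCl3·7H2O, MeOH, −40 °C
Reagents that add atoms: none
Why: Luche 1,2-reduction: the β-face of the C6 carbonyl is blocked by the syn-axial C10 and C4 methyls, so hydride should add from the α-face and give the axial 6β-alcohol.

Step 10
Reactants: 14 6β,11-diol; 15 umbelliferone
Product: 16 C11 umbelliferyl ether
Conditions: PPh3, DIAD, THF, 0 °C → rt
Reagents that add atoms: none
Why: Mitsunobu etherification with the acidic phenol engages the primary C11 hydroxyl selectively, because the hindered axial C6 hydroxyl forms its oxyphosphonium ion far more slowly; no stereocentre is touched.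

Step 11
Reactants: 16 C11 umbelliferyl ether
Product: 17 6α-acetate
Conditions: PPh3, DIAD, AcOH, toluene, 0 °C → rt
Reagents that add atoms: acetic acid, CC(=O)O
Why: Mitsunobu esterification with inversion: acetate displaces the axial allylic oxyphosphonium group at C6 from the open α-face (SN2), turning the 6β-alcohol into the equatorial 6α-acetate.

Step 12
Reactants: 17 6α-acetate
Product: 18 3β-alcohol
Conditions: HF·pyridine, THF–pyridine, 0 °C → rt
Reagents that add atoms: none
Why: Buffered fluoride cleavage of the silyl ether, under which the allylic acetate, the aryl ether and the coumarin lactone should survive.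

Step 13
Reactants: 18 3β-alcohol
Product: 19 CNP0140705.2
Conditions: Dess–Martin periodinane, NaHCO3, CH2Cl2, rt
Reagents that add atoms: none
Why: Dess–Martin oxidation of the secondary C3 alcohol to the ketone under neutral conditions removes the controlling C3 stereocentre and gives the target.

Compound list
1 | 4-methylcyclohex-2-en-1-one (racemic; its stereocentre is lost in step 1) | CC1CCC(=O)C=C1 | starting material
2 | 2,2,4-trimethylcyclohex-3-en-1-one | CC1=CC(C)(C)C(=O)CC1 | intermediate
3 | (1R)-2,2,4-trimethylcyclohex-3-en-1-ol | O[C@@H]1CCC(C)=CC1(C)C | intermediate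
4 | tert-butyldimethyl{[(1R)-2,2,4-trimethylcyclohex-3-en-1-yl]oxy}silane | CC(C)(C)[Si](C)(C)O[C@@H]1CCC(C)=CC1(C)C | intermediate
5 | (4R)-4-[(tert-butyldimethylsilyl)oxy]-8,8-dichloro-1,5,5-trimethylbicyclo[4.2.0]octan-7-one, cis-fused, OTBS cis to the C1 methyl (not isolated) | O=C1C(Cl)(Cl)[C@]2(C)CC[C@@H](O[Si](C)(C)C(C)(C)C)C(C)(C)[C@H]12 | intermediate
6 | (1S,4R,6R)-4-[(tert-butyldimethylsilyl)oxy]-1,5,5-trimethylbicyclo[4.2.0]octan-7-one, cis-fused, OTBS cis to the C1 methyl | O=C1C[C@]2(C)CC[C@@H](O[Si](C)(C)C(C)(C)C)C(C)(C)[C@H]12 | intermediate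
7 | 3-(trimethylsilyl)prop-2-yn-1-ol | OCC#C[Si](C)(C)C | starting material
8 | [3-(chloromethoxy)prop-1-yn-1-yl]trimethylsilane | ClCOCC#C[Si](C)(C)C | intermediate
9 | cyclobutanone 6 carrying on C8 (drimane C9) a {[3-(trimethylsilyl)prop-2-yn-1-yl]oxy}methyl group cis to the angular methyl | O=C1[C@@H](COCC#C[Si](C)(C)C)[C@]2(C)CC[C@@H](O[Si](C)(C)C(C)(C)C)C(C)(C)[C@H]12 | intermediate
10 | 3β-[(tert-butyldimethylsilyl)oxy]-11,12-epoxy-7-(trimethylsilyl)-5β-drim-7-en-6-one: cis-fused decalin enone with the oxolane C9–C11H2–O–C12H2–C8, C11 cis to the C10 methyl | O=C1C([Si](C)(C)C)=C2COC[C@H]2[C@]3(C)CC[C@@H](O[Si](C)(C)C(C)(C)C)C(C)(C)[C@H]13 | intermediate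
11 | 3β-[(tert-butyldimethylsilyl)oxy]-11-hydroxy-7-(trimethylsilyl)-5β-drim-8(12)-en-6-one, C7 epimers (not isolated) | O=C1C([Si](C)(C)C)C(=C)[C@@H](CO)[C@]2(C)CC[C@@H](O[Si](C)(C)C(C)(C)C)C(C)(C)[C@H]12 | intermediate
12 | 3β-[(tert-butyldimethylsilyl)oxy]-11-hydroxy-5β-drim-7-en-6-one, cis-fused (not isolated) | O=C1C=C(C)[C@@H](CO)[C@]2(C)CC[C@@H](O[Si](C)(C)C(C)(C)C)C(C)(C)[C@H]12 | intermediate
13 | 3β-[(tert-butyldimethylsilyl)oxy]-11-hydroxy-5α-drim-7-en-6-one, trans-fused, C11 cis to the C10 methyl | O=C1C=C(C)[C@@H](CO)[C@]2(C)CC[C@@H](O[Si](C)(C)C(C)(C)C)C(C)(C)[C@@H]12 | intermediate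
14 | 3β-[(tert-butyldimethylsilyl)oxy]-5α-drim-7-ene-6β,11-diol (6-OH cis to the C10 methyl) | O[C@H]1C=C(C)[C@@H](CO)[C@]2(C)CC[C@@H](O[Si](C)(C)C(C)(C)C)C(C)(C)[C@@H]12 | intermediate
15 | umbelliferone (7-hydroxy-2H-chromen-2-one) | Oc1ccc2ccc(=O)oc2c1 | starting material
16 | 3β-[(tert-butyldimethylsilyl)oxy]-11-[(2-oxo-2H-chromen-7-yl)oxy]-5α-drim-7-en-6β-ol | O[C@H]1C=C(C)[C@@H](COc2ccc3ccc(=O)oc3c2)[C@]2(C)CC[C@@H](O[Si](C)(C)C(C)(C)C)C(C)(C)[C@@H]12 | intermediate
17 | 3β-[(tert-butyldimethylsilyl)oxy]-11-[(2-oxo-2H-chromen-7-yl)oxy]-5α-drim-7-en-6α-yl acetate (6-OAc trans to the C10 methyl) | CC(=O)O[C@@H]1C=C(C)[C@@H](COc2ccc3ccc(=O)oc3c2)[C@]2(C)CC[C@@H](O[Si](C)(C)C(C)(C)C)C(C)(C)[C@@H]12 | intermediate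
18 | 3β-hydroxy-11-[(2-oxo-2H-chromen-7-yl)oxy]-5α-drim-7-en-6α-yl acetate | CC(=O)O[C@@H]1C=C(C)[C@@H](COc2ccc3ccc(=O)oc3c2)[C@]2(C)CC[C@@H](O)C(C)(C)[C@@H]12 | intermediate
19 | CNP0140705.2, (1R,4R,4aS,8aS)-3,4a,8,8-tetramethyl-7-oxo-4-{[(2-oxo-2H-chromen-7-yl)oxy]methyl}-1,4,4a,5,6,7,8,8a-octahydronaphthalen-1-yl acetate | CC(=O)O[C@@H]1C=C(C)[C@@H](COc2ccc3ccc(=O)oc3c2)[C@]2(C)CCC(=O)C(C)(C)[C@@H]12 | target

Total step count: 13. Longest linear sequence: 12 steps (steps 1–4 and 6–13, from 1).

Steps most likely to fail

Step 7. The rhodium acyl may lose CO, rhodium may insert into the C6–C5 bond, or the silyl-capped alkyne may insert too slowly.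

Step 8. Equilibration through the extended dienolate may scramble C9 or extrude formaldehyde from the C9 hydroxymethyl group before C5 has inverted. Fallback, kinetic instead of thermodynamic control at C5: the sequence is stopped at 12 (SmI2, then K2CO3/MeOH at 0 °C, isolation). LiN(iPr)2 (2.2 equiv, THF, −78 °C) removes the α′ proton at C5 from the alkoxide of 12, and acetic acid at −78 °C protonates the cross-conjugated dienolate on the face anti to the C10 methyl, which comes back to the route at 13. No new compound is made (F0).

Step 11. The axial oxyphosphonium group at C6 may be lost by E2 elimination with the anti-periplanar C5–H, giving the 5,7-diene instead of substitution. Fallback, thermodynamic control at C6: from 13, an equilibrating Meerwein–Ponndorf–Verley reduction (Al(OiPr)3, iPrOH, toluene, 80 °C, acetone distilled off) should give the equatorial alcohol, 6α,11-diol F1. Mitsunobu etherification of its primary hydroxyl with 15 gives 6α-hydroxy aryl ether F2, and Ac2O/4-(dimethylamino)pyridine/pyridine comes back to the route at 17.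

Further compounds
F0 | step 8 | none | none
F1 | step 11 | 3β-[(tert-butyldimethylsilyl)oxy]-5α-drim-7-ene-6α,11-diol | O[C@@H]1C=C(C)[C@@H](CO)[C@]2(C)CC[C@@H](O[Si](C)(C)C(C)(C)C)C(C)(C)[C@@H]12
F2 | step 11 | 3β-[(tert-butyldimethylsilyl)oxy]-11-[(2-oxo-2H-chromen-7-yl)oxy]-5α-drim-7-en-6α-ol | O[C@@H]1C=C(C)[C@@H](COc2ccc3ccc(=O)oc3c2)[C@]2(C)CC[C@@H](O[Si](C)(C)C(C)(C)C)C(C)(C)[C@@H]12
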